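The charge holds 0.0800 M more substrate than partner, and each turnover takes one of each, so substrate stays over in this flask. But the question concerns a much earlier moment.

substrate 0.40 M; partner 0.320 M; free catalyst 2.0 mM

1. the form that holds most of the catalyst when 10% of the substrate are converted (catalyst intermediate B / catalyst intermediate D / catalyst intermediate C / catalyst intermediate A / free catalyst)
2. its share of the catalyst then

    substrate + free catalyst → catalyst intermediate A (k1 = 17.3 M⁻¹ h⁻¹)
    partner + catalyst intermediate A ⇌ catalyst intermediate B (K2 = 122 M⁻¹, k2 = 143 M⁻¹ h⁻¹)
    catalyst intermediate B → catalyst intermediate C (k3 = 53.0 h⁻¹)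
    catalyst intermediate C → by-product + catalyst intermediate D (k4 = 42.6 h⁻¹)
    catalyst intermediate D → free catalyst + target (k5 = 216 h⁻¹)
    partner → decomposed reagent (k6 = 0.191 h⁻¹)

I count turnovers. The mark needs 20.0 turnovers per catalyst. A form waiting for a reagent stops for one over its rate constant times that reagent. A form that simply moves on stops for one over its constant. The way back from intermediate B runs at 1.17 h⁻¹ against 53.0 h⁻¹ forward, so I drop it. At the charge the stops are:

0.145 h at free catalyst + 0.0219 h at intermediate A + 0.0470 h at intermediates B, C and D

Their sum, 0.213 h, is the round time, the time one catalyst needs for one turnover. While the cycle runs steadily, each form's share of the catalyst is its stop over the round time.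

So this flask reaches the mark near 4.27 h, if the round stays as it is at the charge. The partner decomposes meanwhile at 0.191 h⁻¹, and the turnovers take 0.0400 M of it, which leaves about 0.102 M. The neighbouring flask has twice the free catalyst. It needs 10.0 turnovers per catalyst, so I expect it at the mark near 2.13 h. Because that time is shorter, it should arrive with more partner, about 0.173 M.

In this flask at the mark I reckon:

0.161 h at free catalyst + 0.0688 h at intermediate A + 0.0470 h at the rest = 0.276 h

The longest stop marks the resting state, free catalyst, with a share of 58.1%.

The forecast says free catalyst at 57%, on the grounds that “Substrate binding is the slowest step per cycle”.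

The flask gives free catalyst at 58.3%, at 4.75 h. At 2.61 h, the rate at which this flask makes intermediate B, over the rate at which it uses it up, each step taken net, is 0.999. Over this flask's 20.0 turnovers the mean round is 0.237 h, longer than the 0.213 h at the charge. With twice the free catalyst, the time to the mark is 0.479 of this flask's, or 2.28 h, so that flask's mean round is 0.228 h.

(All constants come from no measurement; the run is a simulation.)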